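(The rate constants are invented, and the outcome is calculated.)

Count the turnovers of the second catalyst first: how many lifetimes of intermediate it delivers before it decays.

| flask | starting material | reagent | protic impurity | free catalyst | second catalyst | time | remark |
|---|---|---|---|---|---|---|---|
| south-west | 0.50 mM (fed, over 12.0 s) | 0.400 mM | 0.0250 mM | 6.5 µM | 25 µM | 15 s | all but starting material at the start; starting material goes in evenly over 12.0 s, the run ends at 15 s |
| north-east | 0.50 mM | 0.400 mM | 0.0250 mM | 6.5 µM | 25 µM |  | one stirred flow tank at steady state, fed with the mixture as stated, mean residence time 75.0 s |
| east | 0.50 mM | 0.400 mM | 0.0250 mM | 6.5 µM | 25 µM | 15 s | a closed flask charged with all of it at once and left for 15 s |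
| north | 0.50 mM | 0.400 mM | 0.0250 mM | 6.5 µM | 25 µM |  | a single well-mixed tank run continuously and read at steady state, 15 s in it on average |

    reagent + second catalyst + intermediate → second catalyst + product (k1 = 1.3 × 10⁷ M⁻² s⁻¹)
    starting material + free catalyst → free catalyst + intermediate (k2 = 4900 M⁻¹ s⁻¹)
    starting material + protic impurity → quenched substrate (k3 = 1600 M⁻¹ s⁻¹)
    second catalyst → spent catalyst (k4 = 0.053 s⁻¹)

- the stated concentrations are those of everything mixed, before any reaction; amounts are the same in each set-up
- the feed brings no volume worth counting
- run time (south-west): 15 s

1. the set-up with the highest amount of intermediate at the outlet or at the end, in percent of the starting material put in ("none" if the first two lie within 2 percentage points) (south-west / north-east / east / north / none)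
2. amount of intermediate at the outlet or at the end, in percent of the starting material put in, south-west
3. amount of intermediate at the outlet or at the end, in percent of the starting material put in, north-east
4. amount of intermediate at the outlet or at the end, in percent of the starting material put in, east
5. amount of intermediate at the outlet or at the end, in percent of the starting material put in, north

Three frequencies carry the reckoning. With reagent and second catalyst as charged, intermediate leaves at kR (a pseudo-first-order constant). Starting material becomes intermediate at kF, and second catalyst decays at kD.

kR = 0.130 s⁻¹, kF = 0.0318 s⁻¹, kD = 0.053 s⁻¹

n(t) = (kR/kD)(1 − e^(−kD·t)) = 1.35 at 15 s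

Call n the removal count, the number of intermediate lifetimes delivered so far by the second catalyst.

Take the east flask in slow motion. In the first instants protic impurity reacts, with a half-life of 0.866 s against starting material, far shorter than the 22 s of starting material going to intermediate. It takes 5.00% of the starting material with it.

In the middle, the half-life of intermediate by step 1 stands at 5.3 s only with the other concentrations as charged. It lengthens as the run goes on, because second catalyst halves every 13.1 s, shorter than the 15 s of the run.

By the end, east has formed F:

F = 0.180 mM

Intermediate born at 7.50 s stands for the whole. It sees n = 0.545, so this reckoning leaves 21.0% in east.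

In a stirred tank, n = kR·τ/(1 + kD·τ) for mean residence time τ, and at the outlet n is product per intermediate. Reagent as charged gives:

north: n = 1.09, F = 0.154 mM

north-east: n = 1.96, F = 0.335 mM

Product takes reagent, so assume half of F has gone on and scale n to that reagent level:

north: n = 0.878, intermediate F/(1 + n) = 16.4%

north-east: n = 1.14, intermediate = 31.3%

The shares going on, n/(1 + n), come to 46.8% and 53.3%, near the half assumed. South-west doses over 12.0 s, so its intermediate is born late, and this reckoning stops there. Among the other flasks, it puts north-east ahead.

The forecast named north-east, with 16.5% south-west, 32% north-east, 21.7% east and 16.4% north. Its ground for the removal is that consumption “falls as the second catalyst decays”. It stands above this reckoning by 0.7 percentage points in north-east and 0.70 points in east.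

The simulation gives 16.5% south-west, 32.0% north-east, 21.7% east and 16.4% north, so north-east stands highest. At the north-east outlet product stands at 35.2%, or 1.10 per intermediate, with reagent at 0.224 mM; the count at that reagent level is 1.10. South-west with 0.10 mM of second catalyst has a closed count of 5.38 at 15 s, reagent as charged, and holds 8.75% intermediate beside 14.4% product.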